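## Structural features

The target is a briarane. Ring A is a cyclohexene (C1, C10–C14, C13=C14), ring B a ten-membered carbocycle (C1–C10) holding the (Z)-trisubstituted C5=C6 alkene, and ring C a γ-lactone (C7, C8, C17, C19, O).

Rings A and B are trans-fused at C1–C10 (15-CH3 β, 10-H α). Rings B and C share C7–C8, with 7-H and 8-OH on opposite faces.

All nine stereocentres are contiguous. They run C12–C11–C10–C1–C2 on one arm and C10–C9–C8(–C17)–C7 on the other, and the quaternary C1 is wedged between the C2 acetate and C10.

In ring A the 11-CH3 (β) and 12-OH (α) are trans-diaxial and 11-CH3 is syn-axial to 15-CH3, so C11 is the less stable epimer whenever C12 is a ketone.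

The fragile groups are two secondary acetates next to free hydroxyls (acyl migration), a tertiary β-hydroxy lactone (retro-aldol, dehydration), an allylic alcohol, and the α-oxygenated positions C7 and C9.

The real difficulty is ring B. An end-to-end closure must overcome transannular strain beside the neopentyl C2, must deliver a Z alkene that a ring of this size does not enforce, and leaves C2, C7, C8 and C9 on a mobile ring.

The feature exploited is that C2 and C8 both carry oxygen and face each other across ring B. An added C2–C8 bond divides ring B into a cyclopentane (C1, C2, C8, C9, C10) and a cycloheptene (C2–C8). That cyclopentane together with ring A is the hydrindane delivered by the Hajos–Parrish–Eder–Sauer–Wiechert reaction, so ring B is uncovered by oxidative scission of a C2–C8 diol.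

## Logic of the disconnections

**42 ⇒ 39.** No skeletal bond is cut. The O12–H becomes an O12–PMB ether, the O2 acetyl is removed, and C2–H is exchanged for a C2 ketone.
- Reason: the acetate/hydroxyl pattern and the allylic alcohol are the most fragile features and belong at the end.
- Gain: one stereocentre fewer, and a trigonal C2, which is what the key step delivers.
- Demand: hydride must reach one face of a neopentyl ketone in a mobile ring (reagent control), and acetylation must spare the tertiary 8-OH.

**39 ⇒ 37.** The C8–C17 bond of ring C is cut.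
- Reason: a propanoate unit tethered on O7 can create the C8 carbinol and C17 together.
- Gain: ring C and two stereocentres disappear, and C8 becomes the second carbonyl of a dione.
- Demand: the ester enolate must form without base and must choose C8 over C2.

**37 ⇒ 35 (key).** A C2–C8 bond is added and both ketones become tertiary carbinols. In one sentence: ring B is not closed but uncovered, by glycol scission of the ring-fusion diol of a 6-5-7 tricycle.
- Reason: C2 and C8 are the only pair of oxygenated ring B carbons whose connection gives two common rings and leaves C7 and C9 untouched.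
- Gain: the medium ring, its Z alkene and its stereocentres become problems of a rigid hydrindane-fused cycloheptene.
- Demand: the C2/C8 diol must be cis and must be the only free 1,2-diol.

**35 ⇒ 30.** The C8–O and C9–O bonds are cut back to a C8=C9 alkene, and the O7 acyl group is exchanged for a silyl group.
- Reason: the 2β-OH can steer oxygen to the β face, and C9 can then be inverted by acetate.
- Gain: three heteroatom bonds are traced to one alkene.
- Demand: chemoselectivity among three alkenes, and attack at C9 rather than C8.

**30 ⇒ 29.** C5=C6 is cut inside the seven-membered ring.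
- Reason: at this ring size metathesis is fast and can only give the Z alkene.
- Gain: the tricycle becomes a hydrindene with two side chains.
- Demand: both chains must lie within reach on the same side.

**29 ⇒ 26 + 27.** C2–C3 is cut.
- Reason: C2 is a ketone flanked by the quaternary C1, whose β methyl dictates α attack.
- Gain: a commercial C5 unit is split off.
- Demand: clean 1,2-addition to a hindered enone.

**26 ⇒ 19 + 20.** C7–C8 is cut and C8=C9 is saturated.
- Reason: an anti-aldol on the α face of the only possible enolate sets C7 from C1.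
- Gain: the side chain becomes acrolein.
- Demand: later desaturation must erase C8 but not C7.

**19 ⇒ 9.** The C12–O bond is removed, C13=C14 is moved back to C11=C12, and the C2 ketone is masked.
- Reason: syn hydroboration of C11=C12 from the α face is the one operation that places 11-CH3 axial.
- Gain: three ring A features are traced to one alkene.
- Demand: every step must obey trans-diaxial stereoelectronics.

**9 ⇒ 4.** The C10–H bond is removed, the alkene returns to C10=C11 and C12 becomes a ketone.
- Reason: a suprafacial hydrogen shift from C12 to C10 gives the trans fusion that hydrogenation of such enones does not.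
- Gain: two stereocentres fewer.
- Demand: a 12β alcohol, and inversion at C12.

**4 ⇒ 1 + 2.** C10=C11 and C1–C14 are cut.
- Reason: this is the retron of a Michael addition followed by an amino-acid-catalysed aldol condensation.
- Gain: two achiral commercial compounds.
- Demand: enantiotopic group selection at C1.

## Other disconnections considered

**Alternative 1:** The cut is C5=C6 of ring B (the first idea; closing C6–C7 by a Nozaki–Hiyama–Kishi reaction is the same in spirit). The forward key step is ring-closing metathesis of the fully decorated seco-diene A1 at high dilution.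
- The closure is end to end, so it pays the full transannular strain and entropy of a ten-membered ring.
- It joins a 1,1-disubstituted alkene to a branched allylic one, with dimerisation as the easier outlet.
- A ring of ten atoms tolerates both alkene geometries, so Z is not secured by structure.
- All nine stereocentres must be assembled beforehand on open chains hanging from ring A.
- The chosen plan forms the same alkene in a seven-membered ring, where Z is the only option, and sets the stereocentres on a rigid frame.

**Alternative 2:** The cut is C9–C10, with C2–C7 reconnected. The forward key step is an anionic oxy-Cope ring expansion of the dialkenylcyclohexenol A2, followed by methylation of the C1 enolate to give A3. It is convergent and expands a six- to a ten-membered ring, but several points weigh against it.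
- The ketone needed to make A2 carries a doubly allylic α-hydrogen at C7 and should slip into conjugation.
- C9 has to bond to C10 on the face that bears the 11-CH3.
- A3 contains a conjugated 5,7-diene in which only C7=C8 may be oxidised.
- C17–C19, C1 (methylation), C2, C7 and C8 would all be set on the flexible ring, and C13=C14 is still missing.
- More stereocentres depend on medium-ring conformation than in the chosen plan, which leaves only C2 and C8.

**Alternative 3:** The cut is C3–C4, with O bridging C2 and C6. The forward key step is a Claisen ring expansion of the 2-methyleneoxocane A4, made by methylenation of the eight-membered lactone A5. Heating would form C3–C4, break O–C6 and leave the C2 carbonyl and C5=C6 in place.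
- Mechanistically it is attractive: the eight-membered ring can only hold the C6–C7 bond pseudo-axial in the chair transition state, which means Z.
- It trades one medium ring for another. A5 requires lactonisation of a neopentyl acid onto a hindered secondary alcohol.
- It needs an extra stereocentre at C6 that is then destroyed, and it excludes every other ester during methylenation.
- It creates no stereocentre, and it would cost more steps for a smaller gain.

Key step: step 21

Remark: briarane numbering (C15 on C1, C16 on C5, C18 on C17, C19 = lactone carbonyl, C20 on C11) is used for every intermediate, and α/β refer to the usual drawing with the C15 methyl β. Compound 34 is used as the racemate, so 35–37 are epimer mixtures at the bromine-bearing carbon, which is erased in step 22.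

## Steps

Step 1
Reactants: 1 2-methylcyclopentane-1,3-dione; 2 pent-1-en-3-one
Product: 3 2-methyl-2-(3-oxopentyl)cyclopentane-1,3-dione
Conditions: H2O, AcOH (cat.), 75 °C
Reagents that add atoms: none
Why: Michael addition of the acidic cyclic 1,3-dione to the enone forms C1–C14; the product is achiral, so no selectivity is required.

Step 2
Reactants: 3 2-methyl-2-(3-oxopentyl)cyclopentane-1,3-dione
Product: 4 (7aS)-4,7a-dimethyl-2,3,7,7a-tetrahydro-1H-indene-1,5(6H)-dione
Conditions: L-phenylalanine, (1S)-(+)-camphor-10-sulfonic acid, DMF, 30 → 70 °C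
Reagents that add atoms: none
Why: Hajos–Parrish–Eder–Sauer–Wiechert reaction: the enamine of the ethyl ketone attacks one of the two enantiotopic ring carbonyls and dehydration gives C10=C11. A primary L-amino acid is the usual catalyst for ethyl ketones and should give the 7aS series, which fixes C1.

Step 3
Reactants: 4 (7aS)-enedione
Product: 5 C2 ethylene ketal of 4
Conditions: (TMSOCH2)2, TMSOTf (cat.), CH2Cl2, −78 → −20 °C
Reagents that add atoms: 1,2-bis(trimethylsilyloxy)ethane, C[Si](C)(C)OCCO[Si](C)(C)C
Why: TMSOTf-catalysed silyl-transfer ketalisation under kinetic control; the saturated C2 ketone reacts while the conjugated, tetrasubstituted C12 enone is deactivated and is not deconjugated at low temperature.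

Step 4
Reactants: 5 C2 ketal enone
Product: 6 12β-allylic alcohol
Conditions: NaBH4, CeCl3·7H2O, MeOH, −78 → 0 °C
Reagents that add atoms: none
Why: Luche 1,2-reduction; hydride enters from the α face, opposite the axial 15-CH3, and should give the pseudo-equatorial 12β-alcohol needed for inversion in the next step.

Step 5
Reactants: 6 12β-allylic alcohol
Product: 9 trans-hydrindene ketal (10α-H; C11=C12), via sulfonylhydrazine 7 (not isolated), via allylic diazene 8 (not isolated)
Conditions: 2-nitrobenzenesulfonylhydrazide, PPh3, DEAD, N-methylmorpholine, −30 °C → rt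
Reagents that add atoms: none
Why: Myers reductive allylic transposition: Mitsunobu displacement inverts C12 (12α-N), loss of sulfinate gives 8, and its retro-ene loss of N2 passes hydrogen suprafacially to the α face of C10. This sets the trans ring fusion and moves the alkene to C11=C12.

Step 6
Reactants: 9 trans-hydrindene ketal
Product: 11 11β-methyl-12α-alcohol, via alkylborane 10 (not isolated)
Conditions: BH3·THF, THF, 0 °C → rt; then NaOH, H2O2, 0 °C
Reagents that add atoms: hydrogen peroxide, OO
Why: Hydroboration–oxidation; boron goes to the less substituted C12 and H to C11, both syn from the α face because the β face is screened by the axial 15-CH3. This places 11-CH3 β (axial) and 12-OH α (axial), and oxidation proceeds with retention.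

Step 7
Reactants: 11 11β-methyl-12α-alcohol
Product: 13 C12=C13 alkene, via dichlorophosphate 12 (not isolated)
Conditions: POCl3, pyridine, 0 → 80 °C
Reagents that add atoms: none
Why: E2 dehydration of an axial alcohol; the only hydrogen antiperiplanar to the 12α leaving group is 13β-H, because the axial position at C11 holds the methyl group. The alkene can therefore form only toward C13, and C11 is untouched.

Step 8
Reactants: 13 C12=C13 alkene
Product: 14 12α,13α-epoxide
Conditions: mCPBA, NaHCO3, CH2Cl2, 0 °C
Reagents that add atoms: 3-chloroperoxybenzoic acid, OOC(=O)c1cccc(Cl)c1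
Why: Prilezhaev epoxidation from the α face; the β face is blocked by the pseudo-axial 11-CH3 and the axial 15-CH3.

Step 9
Reactants: 14 12α,13α-epoxide
Product: 17 allylic alcohol ketal (12α-OH; C13=C14), via hydroxy selenide 15 (not isolated), via selenoxide 16 (not isolated)
Conditions: (PhSe)2, NaBH4, EtOH, reflux; then H2O2, THF, 0 °C → rt
Reagents that add atoms: none
Why: Epoxide-to-allylic-alcohol transposition by selenolate opening and selenoxide syn-elimination. The Fürst–Plattner rule directs PhSe to C13 (β, axial), as in 2α,3α-epoxy steroids, leaving 12α-OH, and the selenoxide eliminates away from the carbinol toward C14.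

Step 10
Reactants: 17 allylic alcohol ketal
Product: 18 12-O-PMB ether
Conditions: NaH, PMBCl, Bu4NI (cat.), DMF, 0 °C → rt
Reagents that add atoms: 4-methoxybenzyl chloride, COc1ccc(CCl)cc1
Why: Williamson etherification; the ketal is stable to base, and the PMB group is orthogonal to the silyl ether and acetates that follow.

Step 11
Reactants: 18 12-O-PMB ether
Product: 19 hydrindenone (C2 ketone)
Conditions: 1 M HCl, THF, rt
Reagents that add atoms: water, O
Why: Acid hydrolysis of the ketal; the PMB ether survives dilute acid, and the C13=C14 alkene cannot move into conjugation because C1 carries no hydrogen.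

Step 12
Reactants: 19 hydrindenone; 20 acrolein
Product: 22 anti-aldol (7S; 8α side chain), via boron enolate 21 (not isolated)
Conditions: Cy2BCl, Et3N, Et2O, 0 °C; 20, −78 °C; then H2O2, MeOH, pH 7 buffer, 0 °C
Reagents that add atoms: none
Why: Boron-mediated aldol through a Zimmerman–Traxler chair; the ring-locked E-enolate (only C8 is enolisable) gives the anti adduct. The aldehyde approaches the α face opposite 15-CH3, and together these translate C1 into the 7S carbinol.

Step 13
Reactants: 22 anti-aldol
Product: 23 7-O-TBS ether
Conditions: TBSOTf, 2,6-lutidine, CH2Cl2, −78 °C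
Reagents that add atoms: tert-butyldimethylsilyl triflate, CC(C)(C)[Si](C)(C)OS(=O)(=O)C(F)(F)F
Why: Silylation at low temperature with a hindered base avoids retro-aldol and dehydration of the β-hydroxy ketone.

Step 14
Reactants: 23 7-O-TBS ether
Product: 26 2-substituted cyclopentenone (C8=C9), via α-selenide 24 (not isolated), via selenoxide 25 (not isolated)
Conditions: LiN(iPr)2, THF, −78 °C; PhSeBr; then H2O2, pyridine, CH2Cl2, 0 °C
Reagents that add atoms: none
Why: α-Selenenylation and selenoxide syn-elimination; C8 is the only enolisable position, and the selenoxide eliminates toward C9 rather than toward the oxygen-bearing C7. C8 is erased on purpose while C7 is kept.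

Step 15
Reactants: 26 cyclopentenone; 27 4-bromo-2-methylbut-1-ene
Product: 29 tertiary allylic alcohol (2β-OH), via Grignard reagent 28 (not isolated)
Conditions: 27, Mg, THF; then 26, LaCl3·2LiCl, THF, −30 → 0 °C
Reagents that add atoms: none
Why: Lanthanide-promoted 1,2-addition of a Grignard reagent to an enone without α-hydrogens. As with 17-oxo steroids, the neighbouring β methyl forces α attack, so the chain is α and the hydroxyl β (a temporary stereocentre).

Step 16
Reactants: 29 tertiary allylic alcohol
Product: 30 6-5-7 tricycle (C5=C6 in the cycloheptene)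
Conditions: second-generation Grubbs catalyst (5 mol %), CH2Cl2 (2 mM), reflux
Reagents that add atoms: none
Why: Ring-closing metathesis of the only two terminal alkenes to a seven-membered ring; the ring size allows only the Z geometry at C5=C6, and the endocyclic alkenes are inert.

Step 17
Reactants: 30 6-5-7 tricycle
Product: 31 8β,9β-epoxy alcohol
Conditions: VO(acac)2 (cat.), t-BuOOH, CH2Cl2, 0 °C
Reagents that add atoms: tert-butyl hydroperoxide, CC(C)(C)OO
Why: Vanadium-catalysed hydroxyl-directed epoxidation; C8=C9 is the only alkene allylic to a free hydroxyl, and oxygen is delivered syn to the 2β-OH, which makes O2 and O8 cis.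

Step 18
Reactants: 31 8β,9β-epoxy alcohol
Product: 32 9α-acetoxy-2β,8β-diol
Conditions: Ti(OiPr)4, AcOH, CH2Cl2, rt
Reagents that add atoms: acetic acid, CC(=O)O
Why: Ti(OiPr)4-mediated opening of a 2,3-epoxy alcohol at the distal carbon; acetate attacks the secondary C9 from the open α face with inversion, which sets 9α-OAc. The trans O8/O9 relation on the cyclopentane blocks acetyl migration.

Step 19
Reactants: 32 9α-acetoxy-2β,8β-diol
Product: 33 7-alcohol
Conditions: HF·pyridine, pyridine, THF, 0 °C → rt
Reagents that add atoms: none
Why: Fluoride desilylation in a buffered, non-basic medium, which leaves the PMB ether and the acetate in place and avoids base-induced acetyl migration from O9 to O7.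

Step 20
Reactants: 33 7-alcohol; 34 2-bromopropanoyl bromide
Product: 35 7-O-(2-bromopropanoyl) 2β,8β-diol
Conditions: pyridine, CH2Cl2, −20 °C
Reagents that add atoms: none
Why: Acylation of the only secondary hydroxyl; the two tertiary hydroxyls do not compete at low temperature. Capping O7 removes the C7/C8 glycol from the reach of the next reagent.

Step 21
Reactants: 35 7-O-(2-bromopropanoyl) 2β,8β-diol
Product: 37 ring B 2,8-dione, via cyclic lead diester 36 (not isolated)
Conditions: Pb(OAc)4, CH2Cl2, 0 °C
Reagents that add atoms: none
Why: Criegee glycol cleavage used as a ring-merging fragmentation. The two cis (β,β) tertiary hydroxyls at C2 and C8 displace two acetates from tetravalent lead to give the five-membered cyclic diester 36, which collapses in a concerted two-electron step to the C2 and C8 ketones and Pb(OAc)2. The closest known reaction type is the Pb(OAc)4 or periodate scission of ring-fusion diols of bicyclo[5.3.0]- and bicyclo[4.4.0]decanes to cyclodecanediones. No ring is closed by bond formation: the cyclopentane (C1, C2, C8, C9, C10) and the cycloheptene (C2–C8) merge into ring B when their shared bond breaks, so the entropic cost and the dimerisation of an end-to-end closure do not arise. No stereocentre is created; C2 and C8 become trigonal, and C1, C7, C9, C10, C11 and C12 pass through unchanged because none of their bonds takes part and the medium is not basic. The C5=C6 geometry is Z because it was fixed inside the seven-membered ring in step 16 and the alkene is not touched. The selectivity needed is for one glycol only: O7 and O9 are acylated and O12 is a PMB ether, so C2/C8 is the only free 1,2-diol, and its cis geometry was secured by the α-face addition of step 15 and the directed epoxidation of step 17. Alkenes, the α-bromo ester and the PMB ether are inert to Pb(OAc)4 at 0 °C, and the reaction is driven by two new carbonyl groups and by relief of the eclipsing between two vicinal fully substituted carbons.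

Step 22
Reactants: 37 ring B 2,8-dione
Product: 39 hydroxy lactone 2-ketone, via samarium enolate 38 (not isolated)
Conditions: SmI2 (2.2 equiv), THF, −78 °C
Reagents that add atoms: none
Why: SmI2-mediated intramolecular Reformatsky reaction; the C–Br bond is reduced first, and the tether reaches only C8, not C2. Attack occurs on the rotamer with the ring torsion C6–C7–C8–C9 near 150° (the alternative, near 30°, is strained in ring B), which puts 8-OH cis to C6. Trivalent samarium bridges the enolate oxygen, which lies syn to the methyl group, and the ketone oxygen, so 18-CH3 ends cis to 8-OH, which is also the more stable C17 epimer.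

Step 23
Reactants: 39 hydroxy lactone 2-ketone
Product: 40 (2R)-alcohol
Conditions: (S)-Me-CBS oxazaborolidine (0.5 equiv), catecholborane, toluene, −60 → −20 °C
Reagents that add atoms: none
Why: Corey–Bakshi–Shibata reduction; the quaternary C1 and the C3 methylene are a well-differentiated large/small pair, for which the S catalyst should give the 2R carbinol by reagent control. Catecholborane spares the alkenes, the lactone and the acetate.

Step 24
Reactants: 40 (2R)-alcohol
Product: 41 2,9-diacetate 12-O-PMB ether
Conditions: Ac2O, Et3N, DMAP (cat.), CH2Cl2, 0 °C → rt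
Reagents that add atoms: acetic anhydride, CC(=O)OC(C)=O
Why: DMAP-catalysed acetylation of the secondary 2-OH; the tertiary 8-OH beside the lactone is too hindered to compete under these conditions.

Step 25
Reactants: 41 2,9-diacetate 12-O-PMB ether
Product: 42 CNP0222085.1 (target)
Conditions: DDQ, CH2Cl2, pH 7 buffer, 0 °C
Reagents that add atoms: none
Why: Oxidative cleavage of the PMB ether under neutral conditions releases 12α-OH without acyl migration, lactone opening or dehydration.

## Compound list

1 | 2-methylcyclopentane-1,3-dione | CC1C(=O)CCC1=O | starting material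
2 | pent-1-en-3-one (ethyl vinyl ketone) | CCC(=O)C=C | starting material
3 | 2-methyl-2-(3-oxopentyl)cyclopentane-1,3-dione | CCC(=O)CCC1(C)C(=O)CCC1=O | intermediate
4 | (7aS)-4,7a-dimethyl-2,3,7,7a-tetrahydro-1H-indene-1,5(6H)-dione (C2 ketone, C10=C11–C12 enone) | O=C1CC[C@]2(C)C(=O)CCC2=C1C | intermediate
5 | C2 ethylene ketal of 4 | O=C1CC[C@]2(C)C3(OCCO3)CCC2=C1C | intermediate
6 | 12β-allylic alcohol of 5 | O[C@H]1CC[C@]2(C)C3(OCCO3)CCC2=C1C | intermediate
7 | 12α-N-(2-nitrophenylsulfonyl)hydrazine (Mitsunobu adduct) | NN([C@@H]1CC[C@]2(C)C3(OCCO3)CCC2=C1C)S(=O)(=O)c1ccccc1[N+](=O)[O-] | intermediate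
8 | 12α-allylic diazene | N=N[C@@H]1CC[C@]2(C)C3(OCCO3)CCC2=C1C | intermediate
9 | trans-hydrindene ketal, 10α-H, C11=C12 | CC1=CCC[C@]2(C)C3(OCCO3)CC[C@@H]12 | intermediate
10 | 12α-boryl adduct (RBH2), 11β-methyl | C[C@H]1[C@H](B)CC[C@]2(C)C3(OCCO3)CC[C@@H]12 | intermediate
11 | 11β-methyl-12α-alcohol, C2 ketal | C[C@H]1[C@H](O)CC[C@]2(C)C3(OCCO3)CC[C@@H]12 | intermediate
12 | 12α-dichlorophosphate of 11 | C[C@H]1[C@H](OP(=O)(Cl)Cl)CC[C@]2(C)C3(OCCO3)CC[C@@H]12 | intermediate
13 | C12=C13 alkene, 11β-methyl, C2 ketal | C[C@H]1C=CC[C@]2(C)C3(OCCO3)CC[C@@H]12 | intermediate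
14 | 12α,13α-epoxide | C[C@H]1[C@@H]2O[C@@H]2C[C@]3(C)C4(OCCO4)CC[C@@H]13 | intermediate
15 | 13β-phenylselanyl-12α-alcohol | C[C@H]1[C@H](O)[C@@H]([Se]c2ccccc2)C[C@]3(C)C4(OCCO4)CC[C@@H]13 | intermediate
16 | selenoxide of 15 | C[C@H]1[C@H](O)[C@@H]([Se](=O)c2ccccc2)C[C@]3(C)C4(OCCO4)CC[C@@H]13 | intermediate
17 | 12α-hydroxy C13=C14 allylic alcohol, C2 ketal | C[C@H]1[C@H](O)C=C[C@]2(C)C3(OCCO3)CC[C@@H]12 | intermediate
18 | 12-O-PMB ether of 17 | C[C@H]1[C@H](OCc2ccc(OC)cc2)C=C[C@]3(C)C4(OCCO4)CC[C@@H]13 | intermediate
19 | trans-hydrindenone: C2 ketone, 12α-OPMB, 11β-methyl, C13=C14 | C[C@H]1[C@H](OCc2ccc(OC)cc2)C=C[C@]3(C)C(=O)CC[C@@H]13 | intermediate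
20 | acrolein | C=CC=O | starting material
21 | dicyclohexylboron enolate of 19 (C2=C8) | C[C@H]1[C@H](OCc2ccc(OC)cc2)C=C[C@]3(C)C(OB(C2CCCCC2)C2CCCCC2)=CC[C@@H]13 | intermediate
22 | anti-aldol: 8α-[(1S)-1-hydroxyallyl] ketone | C[C@H]1[C@H](OCc2ccc(OC)cc2)C=C[C@]3(C)C(=O)[C@H]([C@@H](O)C=C)C[C@@H]13 | intermediate
23 | 7-O-TBS ether of 22 | C[C@H]1[C@H](OCc2ccc(OC)cc2)C=C[C@]3(C)C(=O)[C@H]([C@@H](O[Si](C)(C)C(C)(C)C)C=C)C[C@@H]13 | intermediate
24 | 8α-phenylselanyl ketone | C[C@H]1[C@H](OCc2ccc(OC)cc2)C=C[C@]3(C)C(=O)[C@@]([Se]c2ccccc2)([C@@H](O[Si](C)(C)C(C)(C)C)C=C)C[C@@H]13 | intermediate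
25 | selenoxide of 24 | C[C@H]1[C@H](OCc2ccc(OC)cc2)C=C[C@]3(C)C(=O)[C@@]([Se](=O)c2ccccc2)([C@@H](O[Si](C)(C)C(C)(C)C)C=C)C[C@@H]13 | intermediate
26 | cyclopentenone (C2 ketone, C8=C9) bearing the (7S)-silyloxyallyl group on C8 | C[C@H]1[C@H](OCc2ccc(OC)cc2)C=C[C@]3(C)C(=O)C([C@@H](O[Si](C)(C)C(C)(C)C)C=C)=C[C@@H]13 | intermediate
27 | 4-bromo-2-methylbut-1-ene | C=C(C)CCBr | starting material
28 | 3-methylbut-3-enylmagnesium bromide | C=C(C)CC[Mg]Br | intermediate
29 | tertiary allylic alcohol: 2β-OH, 2α-(3-methylbut-3-enyl) | C[C@H]1[C@H](OCc2ccc(OC)cc2)C=C[C@]3(C)[C@](O)(CCC(C)=C)C([C@@H](O[Si](C)(C)C(C)(C)C)C=C)=C[C@@H]13 | intermediate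
30 | 6-5-7 tricycle: 2β-OH, C8=C9, C5=C6, 7α-OTBS | C[C@H]1[C@H](OCc2ccc(OC)cc2)C=C[C@]3(C)[C@]4(O)CCC(C)=C[C@H](O[Si](C)(C)C(C)(C)C)C4=C[C@@H]13 | intermediate
31 | 8β,9β-epoxide of 30 | C[C@H]1[C@H](OCc2ccc(OC)cc2)C=C[C@]3(C)[C@]4(O)CCC(C)=C[C@H](O[Si](C)(C)C(C)(C)C)[C@@]45O[C@H]5[C@@H]13 | intermediate
32 | 9α-acetoxy-2β,8β-diol, 7α-OTBS | C[C@H]1[C@H](OCc2ccc(OC)cc2)C=C[C@]3(C)[C@]4(O)CCC(C)=C[C@H](O[Si](C)(C)C(C)(C)C)[C@]4(O)[C@H](OC(C)=O)[C@@H]13 | intermediate
33 | 9α-acetoxy-2β,7α,8β-triol | C[C@H]1[C@H](OCc2ccc(OC)cc2)C=C[C@]3(C)[C@]4(O)CCC(C)=C[C@H](O)[C@]4(O)[C@H](OC(C)=O)[C@@H]13 | intermediate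
34 | 2-bromopropanoyl bromide (racemic) | CC(Br)C(=O)Br | starting material
35 | 7-O-(2-bromopropanoyl)-9α-acetoxy-2β,8β-diol | C[C@H]1[C@H](OCc2ccc(OC)cc2)C=C[C@]3(C)[C@]4(O)CCC(C)=C[C@H](OC(=O)C(C)Br)[C@]4(O)[C@H](OC(C)=O)[C@@H]13 | intermediate
36 | cyclic C2,C8 diester of lead diacetate | C[C@H]1[C@H](OCc2ccc(OC)cc2)C=C[C@]3(C)[C@]45CCC(C)=C[C@H](OC(=O)C(C)Br)[C@]4(O[Pb](OC(C)=O)(OC(C)=O)O5)[C@H](OC(C)=O)[C@@H]13 | intermediate
37 | bicyclo[8.4.0] 2,8-dione: (5Z), 7α-O-(2-bromopropanoyl), 9α-OAc, 12α-OPMB | C[C@H]1[C@H](OCc2ccc(OC)cc2)C=C[C@]3(C)C(=O)CC/C(C)=C\[C@H](OC(=O)C(C)Br)C(=O)[C@H](OC(C)=O)[C@@H]13 | intermediate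
38 | diiodosamarium ester enolate of 37 | C[C@H]1[C@H](OCc2ccc(OC)cc2)C=C[C@]3(C)C(=O)CC/C(C)=C\[C@H](OC(O[Sm](I)I)=CC)C(=O)[C@H](OC(C)=O)[C@@H]13 | intermediate
39 | 9α-acetoxy-8α-hydroxy-12α-OPMB-2-oxobriara-5(Z),13-dien-19,7-olide | CC(=O)O[C@@H]1[C@H]2[C@@H](C)[C@H](OCc3ccc(OC)cc3)C=C[C@]2(C)C(=O)CC/C(C)=C\[C@@H]2OC(=O)[C@H](C)[C@]21O | intermediate
40 | (2R)-alcohol of 39 | CC(=O)O[C@@H]1[C@H]2[C@@H](C)[C@H](OCc3ccc(OC)cc3)C=C[C@]2(C)[C@H](O)CC/C(C)=C\[C@@H]2OC(=O)[C@H](C)[C@]21O | intermediate
41 | 2α,9α-diacetate 12-O-PMB ether | CC(=O)O[C@@H]1[C@H]2[C@@H](C)[C@H](OCc3ccc(OC)cc3)C=C[C@]2(C)[C@H](OC(C)=O)CC/C(C)=C\[C@@H]2OC(=O)[C@H](C)[C@]21O | intermediate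
42 | CNP0222085.1, (1S,2R,5Z,7S,8S,9R,10S,11R,12R,17R)-2,9-diacetoxy-8,12-dihydroxybriara-5,13-dien-19,7-olide | CC(=O)O[C@@H]1[C@H]2[C@@H](C)[C@H](O)C=C[C@]2(C)[C@H](OC(C)=O)CC/C(C)=C\[C@@H]2OC(=O)[C@H](C)[C@]21O | target

## Step count and least certain steps

Total: 25 steps. Longest linear sequence: 25 steps (1 and 2 to 42). Compounds 20, 27 and 34 enter as purchased materials.

**Step 21 (key).** The scission itself should be fast for a cis diol. The likelier failure comes afterwards: transannular aldol closure between C3 and the very electrophilic, doubly α-oxygenated C8 carbonyl, or its hydration, helped by the acetic acid released. Slow ligand exchange at two tertiary hydroxyls is a lesser concern.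

**Step 22.** Electron transfer to the C8 ketone, with loss of the α-acyloxy groups at C7 or C9, may compete with reduction of the C–Br bond. The five-membered closure also has the enolate double bond inside the forming ring, so orbital overlap is poor and protonation of the enolate may win. The fallback makes the C8–C17 bond intermolecularly and closes the lactone afterwards.
- It sets out from 32, which Pb(OAc)4 cleaves to the 7-O-TBS dione F1.
- The zinc enolate from ethyl 2-bromopropanoate (Reformatsky reaction) adds to the more electrophilic C8 ketone from the ring periphery to give the β-hydroxy ester F2.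
- HF·pyridine removes the silyl group with spontaneous lactonisation, returning at 39.

**Step 23.** The conformation of ring B may override the catalyst and erode facial selectivity. Reversible transannular hemiketal formation between 8-OH and the C2 ketone may slow the reduction enough for hydroboration to intervene. Inversion of a wrong epimer by substitution is not realistic at a neopentyl centre. The fallback therefore changes the source of control to an enzyme pocket: a ketoreductase panel with NADPH recycling (glucose, glucose dehydrogenase), sets out from 39 and comes back at 40 without any new compound.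

**Step 18.** The Lewis acid may trigger a semipinacol shift (migration of C3 from C2 to C8, antiperiplanar to the C8–O bond) or opening at C8 instead of substitution at C9. The fallback avoids the epoxide.
- It sets out from 30, which undergoes hydroxyl-directed syn-dihydroxylation with OsO4·TMEDA at −78 °C on the β face to give the 2β,8β,9β-triol F3.
- A Mitsunobu reaction with acetic acid inverts the only secondary hydroxyl, returning at 32. The cis 8β-OH cannot displace the activated oxygen from the rear.

**Step 14.** Deprotonation of the hindered 8β-H may be slow, and the lithium enolate may expel the β-silyloxy group (E1cB) before it is selenenylated. The fallback replaces hard enolisation by soft enolisation.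
- It sets out from 23, which TMSOTf and Et3N convert into the trimethylsilyl enol ether F4.
- PhSeCl at −78 °C then gives the selenide, coming back to the route at 24.

## Further compounds

F1 | step 22 | ring B 2,8-dione, 7α-OTBS | C[C@H]1[C@H](OCc2ccc(OC)cc2)C=C[C@]3(C)C(=O)CC/C(C)=C\[C@H](O[Si](C)(C)C(C)(C)C)C(=O)[C@H](OC(C)=O)[C@@H]13
F2 | step 22 | C8 β-hydroxy ethyl ester (open form of ring C), 7α-OTBS | C[C@H]1[C@H](OCc2ccc(OC)cc2)C=C[C@]3(C)C(=O)CC/C(C)=C\[C@H](O[Si](C)(C)C(C)(C)C)[C@@](O)([C@@H](C)C(=O)OCC)[C@H](OC(C)=O)[C@@H]13
F0 | step 23 | none | none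
F3 | step 18 | 2β,8β,9β-triol, 7α-OTBS | C[C@H]1[C@H](OCc2ccc(OC)cc2)C=C[C@]3(C)[C@]4(O)CCC(C)=C[C@H](O[Si](C)(C)C(C)(C)C)[C@]4(O)[C@@H](O)[C@@H]13
F4 | step 14 | C2=C8 trimethylsilyl enol ether of 23 | C[C@H]1[C@H](OCc2ccc(OC)cc2)C=C[C@]3(C)C(O[Si](C)(C)C)=C([C@@H](O[Si](C)(C)C(C)(C)C)C=C)C[C@@H]13
A1 | alternative 1 | 5,6-seco-diene carrying rings A and C | CC(=O)O[C@H]([C@H]1[C@@H](C)[C@H](O)C=C[C@]1(C)[C@H](OC(C)=O)CCC(C)=C)[C@@]1(O)[C@H](C=C)OC(=O)[C@@H]1C
A2 | alternative 2 | trans-1-(cyclohexenyl)-2-[(E)-2-(methoxymethoxy)vinyl]-4-methylcyclohex-3-en-1-ol | COCO/C=C/[C@@H]1C=C(C)CC[C@@]1(O)C1=C[C@@H](C)[C@H](OCc2ccc(OC)cc2)CC1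
A3 | alternative 2 | ring-expanded, C1-methylated 5(Z),7(E)-dien-2-one | COCO[C@@H]1[C@H]2[C@@H](C)[C@H](OCc3ccc(OC)cc3)CC[C@]2(C)C(=O)CC/C(C)=C\C=C\1
A4 | alternative 3 | ring A-fused 2-methylene-8-isopropenyloxocane (C8 as ethylene ketal) | C[C@H]1[C@H](OCc2ccc(OC)cc2)C=C[C@]3(C)C(=C)O[C@@H](C(C)=C)[C@H](O[Si](C)(C)C(C)(C)C)C2(OCCO2)[C@H](O[Si](C)(C)C(C)(C)C)[C@@H]13
A5 | alternative 3 | parent eight-membered lactone of A4 | C[C@H]1[C@H](OCc2ccc(OC)cc2)C=C[C@]3(C)C(=O)O[C@@H](C(C)=C)[C@H](O[Si](C)(C)C(C)(C)C)C2(OCCO2)[C@H](O[Si](C)(C)C(C)(C)C)[C@@H]13
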